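Heating stays on the list, and the quick number for this flask at 2.5 d is about 22.4%. Friday's run is this flask followed so far, so the reply rests on its readings and on Tuesday's colder run.

| flask | substrate | temperature | remark | time |
|---|---|---|---|---|
| Friday's | 1.3 M | 25 °C | the very flask that is asked about, followed so far |  |
| Tuesday's | 1.3 M | 10 °C | run made earlier |  |
| flask | 1.3 M | 25 °C |  | 2.5 d |

| run | time / h | target / % | substrate / % |
|---|---|---|---|
| Friday's | 3.00 | 36.4 | 26.8 |
| Friday's | 10.0 | 26.0 | 8.7 |
| Friday's | 15.0 | 24.8 | 5.9 |
| Friday's | 25.0 | 22.8 | 2.1 |
| Friday's | 40.0 | 22.1 | 0.6 |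
| Friday's | 50.0 | 22.6 | 0.4 |
| Friday's | 60.0 | 22.4 | 0.2 |
| Tuesday's | 6.00 | 38.4 | 44.2 |
| Tuesday's | 20.0 | 32.0 | 16.4 |
| Tuesday's | 30.0 | 26.4 | 10.9 |
| Tuesday's | 48.0 | 20.2 | 7.1 |
| Tuesday's | 96.0 | 14.4 | 4.0 |
| Tuesday's | 120 | 13.7 | 2.3 |

(each reading ± 0.5 percentage points)

- epsilon: at 2.5 d add substrate, 50.0% of the amount charged, then wait 30 h
- delta: at 2.5 d raise the temperature by 25 K, then wait 30 h
- alpha: change nothing and wait 30 h more

- a species is counted by the substrate in it: one target counts as two
- additions leave the volume as it is
- a reading or a percentage of target counts all its forms, free or not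

- target, in percent of the substrate first charged, at 2.5 d
- the remedy with the largest gain of target, or "none" below 2 percentage points (epsilon / delta / alpha / none)
- target present, in percent of the substrate first charged, after epsilon
- target present, in percent of the substrate first charged, after alpha

Target in Friday's run goes from 22.1% at 40.0 h to 22.4% at 60.0 h, a shift smaller than the scatter of 0.5 percentage points. So waiting looks useless. The useful quantity comes from the material balance of substrate. Call the gap the share of the charge found in neither reading, with target counted by the substrate in it:

gap = charge − [substrate] − [target] = 77.4% (Friday's run, 60.0 h)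

gap = charge − [substrate] − [target] = 84.0% (Tuesday's run, 120 h)

Tuesday's gap is wider by 6.6 points, more than the scatter of one reading. But Tuesday's run is colder and was read later, so these two gaps do not separate temperature from time. The readings do not say what stands in the gap. If part of it can return to target, heating may draw on it, so this reckoning keeps 25 K of heating open and puts no number on it.

The forecast gives 22.4% now, the same reading as above, 22.3% after waiting, 23% after adding substrate, and the choice "none". It parts from this reckoning on heating. Its ground is that “the stall looks like exhaustion rather than equilibrium”.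

The flask gives 22.1% now, 21.9% after waiting and 27.1% after adding substrate. The choice is delta, with gains of 10 points for heating, 4.9 points for adding substrate and −0.24 points for waiting.

    substrate + target → side product (k = 0.00430 /M/min, Ea = 59.0 kJ/mol)
    target ⇌ isomer of the product (K = 1.20, k = 0.00320 /min, Ea = 90.0 kJ/mol, ΔH = −29.0 kJ/mol)
    2 substrate → target (k = 0.00510 /M/min, Ea = 68.0 kJ/mol)
    crystals ⇌ target, rate k4*(cs4 - [target]) while solid is left; crystals form when [target] > cs4 (solubility = 1.20 M, k = 0.0640 /min)
    (constants at 25 °C)

In this flask, two substrate → target had 99.6% of its turnover up to 2.5 d behind it by 30.0 h. Substrate + target → side product ran alongside it and had 77% of its turnover up to 2.5 d behind it by 12.0 h. The gap of 77.4% in this flask holds side product, 50.7% at 60.0 h, and isomer of the product, 26.7%, with crystals at 0%. The neighbour kept at 10 °C has a gap of 76.9% at 60.0 h, with side product at 46.8% and more isomer of the product than this flask, 30.1% against 26.7%.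

All runs were generated by integration with made-up constants, noise included.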